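**Retrosynthetic overview**
1. The C3=C4 double bond comes from loss of water from a 4-hydroxychroman. The phenol is unmasked from its silyl ether just before that.
2. The side chain is cut at C1'–C2'. This gives a chroman-2-ylmethyl triflate and a lithiated (E)-allyl phenyl sulfone made from dihydro-β-ionone by HWE; the sulfone is removed reductively afterwards.
3. The pyran ring is cut at O1–C8a. A tertiary alcohol is cyclised onto an aryl bromide under Pd catalysis, and no bond to C2 is touched.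
4. The key cut is C2–C3: an enantioselective Mukaiyama aldol between the enol silane of 2-bromo-5-silyloxyacetophenone and methyl pyruvate. It sets C2; the ketone oxygen later leaves as water and the ester carbon becomes C1'.
5. Ring order: the benzene and cyclohexene rings are bought. The pyran ring is the only ring formed (step 9), and its double bond is made last (step 19).

Assumption: the carbinol carbon C4 (created in step 6) and the sulfone-bearing carbon (created in step 16) are carried as epimer mixtures and left undefined in the SMILES, because both centres vanish again in steps 19 and 17. Chroman numbering is used throughout.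

**Fragment A (arene, stereocentre, pyran ring)**

Step 1
Reactants: 1 3'-methoxyacetophenone
Product: 2 1-(2-bromo-5-methoxyphenyl)ethanone
Conditions: NBS (1.05 equiv), MeCN, rt, dark
Reagents that add atoms: N-bromosuccinimide, O=C1CCC(=O)N1Br
Why: In this electrophilic aromatic bromination the methoxy group directs bromine to its para position (ortho to the acetyl group), and the polar solvent favours ring over side-chain bromination.

Step 2
Reactants: 2 1-(2-bromo-5-methoxyphenyl)ethanone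
Product: 3 1-(2-bromo-5-hydroxyphenyl)ethanone
Conditions: BBr3 (2 equiv), CH2Cl2, −78 °C to rt; H2O
Reagents that add atoms: none
Why: Lewis-acid cleavage of the aryl methyl ether leaves the ketone and the aryl bromide untouched and frees the phenol for a fluoride-labile protecting group.

Step 3
Reactants: 3 1-(2-bromo-5-hydroxyphenyl)ethanone
Product: 4 1-[2-bromo-5-(triisopropylsilyloxy)phenyl]ethanone
Conditions: TIPSCl, imidazole, DMF, rt
Reagents that add atoms: chlorotriisopropylsilane, CC(C)[Si](Cl)(C(C)C)C(C)C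
Why: The bulky aryl TIPS ether withstands hydrides, anhydrous carbonate, carbanions and dilute acid, and it is removed by fluoride at the end.

Step 4
Reactants: 4 1-[2-bromo-5-(triisopropylsilyloxy)phenyl]ethanone
Product: 5 {1-[2-bromo-5-(triisopropylsilyloxy)phenyl]ethenyloxy}trimethylsilane
Conditions: TMSOTf (1.2 equiv), Et3N (1.5 equiv), CH2Cl2, 0 °C; pentane extraction
Reagents that add atoms: trimethylsilyl trifluoromethanesulfonate, C[Si](C)(C)OS(=O)(=O)C(F)(F)F
Why: Soft enolisation of a methyl ketone with only one enolisable side gives a single enol silane, the nucleophile for the Mukaiyama aldol.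

Step 5 (key step)
Reactants: 5 {1-[2-bromo-5-(triisopropylsilyloxy)phenyl]ethenyloxy}trimethylsilane; 6 methyl pyruvate
Product: 8 methyl (R)-4-[2-bromo-5-(triisopropylsilyloxy)phenyl]-2-hydroxy-2-methyl-4-oxobutanoate, via O-trimethylsilyl aldol adduct 7 (not isolated)
Conditions: Cu(OTf)2 (10 mol %), (R,R)-t-Bu-box [2,2'-(propane-2,2-diyl)bis((4R)-4-tert-butyl-4,5-dihydrooxazole), 11 mol %], THF, −78 °C; then 1 M HCl, THF, 0 °C
Reagents that add atoms: none
Why: In this catalytic enantioselective Mukaiyama aldol the pyruvate chelates divalent copper through both carbonyl oxygens in a square-planar complex, the tert-butyl groups of the (R,R)-ligand block the si face of the ketone, and the enol silane adds to the re face to give the R tertiary carbinol that becomes C2 of the chromene.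

Step 6
Reactants: 8 methyl (R)-4-[2-bromo-5-(triisopropylsilyloxy)phenyl]-2-hydroxy-2-methyl-4-oxobutanoate
Product: 9 (2R)-4-[2-bromo-5-(triisopropylsilyloxy)phenyl]-2-methylbutane-1,2,4-triol (C4 epimers)
Conditions: LiBH4 (3 equiv), THF, 0 °C to rt
Reagents that add atoms: none
Why: This hydride reduction takes both the ketone and the activated α-hydroxy ester (or any lactone formed from them) to alcohols while sparing C–Br and the silyl ether, which removes all retro-aldol and elimination risk; the new C4 centre forms unselectively and is destroyed in step 19.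

Step 7
Reactants: 9 (2R)-4-[2-bromo-5-(triisopropylsilyloxy)phenyl]-2-methylbutane-1,2,4-triol
Product: 10 (2R)-4-[2-bromo-5-(triisopropylsilyloxy)phenyl]-2,4-dihydroxy-2-methylbutyl pivalate (C4 epimers)
Conditions: PivCl (1.1 equiv), pyridine, CH2Cl2, 0 °C
Reagents that add atoms: pivaloyl chloride, CC(C)(C)C(=O)Cl
Why: In this selective acylation the bulky acid chloride takes the primary alcohol ahead of the hindered benzylic secondary and the tertiary alcohol, and a pivalate resists acyl migration.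

Step 8
Reactants: 10 (2R)-4-[2-bromo-5-(triisopropylsilyloxy)phenyl]-2,4-dihydroxy-2-methylbutyl pivalate
Product: 11 (2R)-4-[2-bromo-5-(triisopropylsilyloxy)phenyl]-4-(tert-butyldimethylsilyloxy)-2-hydroxy-2-methylbutyl pivalate (C4 epimers)
Conditions: TBSCl (1.5 equiv), imidazole, DMF, rt to 40 °C
Reagents that add atoms: tert-butylchlorodimethylsilane, CC(C)(C)[Si](C)(C)Cl
Why: TBSCl with imidazole silylates the secondary benzylic alcohol but not the tertiary one, which stays free as the nucleophile for ring closure.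

Step 9
Reactants: 11 (2R)-4-[2-bromo-5-(triisopropylsilyloxy)phenyl]-4-(tert-butyldimethylsilyloxy)-2-hydroxy-2-methylbutyl pivalate
Product: 12 [(2R)-4-(tert-butyldimethylsilyloxy)-2-methyl-6-(triisopropylsilyloxy)chroman-2-yl]methyl pivalate (C4 epimers)
Conditions: Pd(OAc)2 (5 mol %), 2-(di-tert-butylphosphino)-1,1'-binaphthyl (6 mol %), Cs2CO3 (1.5 equiv), dry toluene, 80 °C
Reagents that add atoms: none
Why: In this intramolecular Buchwald-type C–O coupling zerovalent palladium inserts into C–Br and reductive elimination closes the six-membered ring, a tertiary alkoxide cannot undergo β-hydride elimination, and only O–H and C–Br are broken so C2 keeps its configuration.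

Step 10
Reactants: 12 [(2R)-4-(tert-butyldimethylsilyloxy)-2-methyl-6-(triisopropylsilyloxy)chroman-2-yl]methyl pivalate
Product: 13 [(2R)-4-(tert-butyldimethylsilyloxy)-2-methyl-6-(triisopropylsilyloxy)chroman-2-yl]methanol (C4 epimers)
Conditions: i-Bu2AlH (2.5 equiv), CH2Cl2, −78 °C; aq. potassium sodium tartrate
Reagents that add atoms: none
Why: Reductive ester cleavage removes the pivalate without acid, base or fluoride, so both silyl ethers stay in place.

Step 11
Reactants: 13 [(2R)-4-(tert-butyldimethylsilyloxy)-2-methyl-6-(triisopropylsilyloxy)chroman-2-yl]methanol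
Product: 14 [(2R)-4-(tert-butyldimethylsilyloxy)-2-methyl-6-(triisopropylsilyloxy)chroman-2-yl]methyl trifluoromethanesulfonate (C4 epimers)
Conditions: Tf2O (1.2 equiv), pyridine (2.5 equiv), CH2Cl2, −78 to −10 °C; used at once
Reagents that add atoms: trifluoromethanesulfonic anhydride, O=S(=O)(OS(=O)(=O)C(F)(F)F)C(F)(F)F
Why: Sulfonylation supplies the very good leaving group that a neopentyl-type carbon needs, and the triflate can be handled because it has no β-hydrogen and the β-oxygen disfavours ionisation.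

**Fragment B (side chain)**

Step 12
Reactants: 15 dihydro-β-ionone [4-(2,6,6-trimethylcyclohex-1-en-1-yl)butan-2-one]; 16 triethyl phosphonoacetate
Product: 18 ethyl (2E)-3-methyl-5-(2,6,6-trimethylcyclohex-1-en-1-yl)pent-2-enoate, via sodium phosphonoacetate carbanion 17 (not isolated)
Conditions: NaH (1.3 equiv), THF, 0 °C to reflux; chromatography to remove the Z isomer (E:Z about 4–5:1)
Reagents that add atoms: none
Why: The Horner–Wadsworth–Emmons olefination of the methyl ketone with a stabilised phosphonate favours the E enoate under thermodynamic control, and the minor Z ester is separable on silica.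

Step 13
Reactants: 18 ethyl (2E)-3-methyl-5-(2,6,6-trimethylcyclohex-1-en-1-yl)pent-2-enoate
Product: 19 (2E)-3-methyl-5-(2,6,6-trimethylcyclohex-1-en-1-yl)pent-2-en-1-ol
Conditions: i-Bu2AlH (2.3 equiv), CH2Cl2, −78 to 0 °C; aq. potassium sodium tartrate
Reagents that add atoms: none
Why: The 1,2-reduction of the enoate gives the allylic alcohol without touching the alkene geometry.

Step 14
Reactants: 19 (2E)-3-methyl-5-(2,6,6-trimethylcyclohex-1-en-1-yl)pent-2-en-1-ol
Product: 20 2-[(3E)-5-bromo-3-methylpent-3-en-1-yl]-1,3,3-trimethylcyclohexene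
Conditions: PBr3 (0.4 equiv), Et2O, −10 to 0 °C; used crude
Reagents that add atoms: phosphorus tribromide, BrP(Br)Br
Why: SN2 displacement of the phosphite ester at the primary allylic carbon at low temperature avoids allylic transposition and E/Z scrambling.

Step 15
Reactants: 20 2-[(3E)-5-bromo-3-methylpent-3-en-1-yl]-1,3,3-trimethylcyclohexene
Product: 21 (2E)-3-methyl-5-(2,6,6-trimethylcyclohex-1-en-1-yl)pent-2-en-1-yl phenyl sulfone
Conditions: PhSO2Na (1.5 equiv), DMF, rt
Reagents that add atoms: sodium benzenesulfinate, [Na+].[O-]S(=O)c1ccccc1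
Why: S-alkylation of the sulfinate (SN2) gives a stable allyl sulfone whose carbanion reacts only at the α-carbon.

**Union and endgame**

Step 16
Reactants: 21 (2E)-3-methyl-5-(2,6,6-trimethylcyclohex-1-en-1-yl)pent-2-en-1-yl phenyl sulfone; 14 [(2R)-4-(tert-butyldimethylsilyloxy)-2-methyl-6-(triisopropylsilyloxy)chroman-2-yl]methyl trifluoromethanesulfonate
Product: 23 (2R)-4-(tert-butyldimethylsilyloxy)-2-methyl-2-[(3E)-4-methyl-2-(phenylsulfonyl)-6-(2,6,6-trimethylcyclohex-1-en-1-yl)hex-3-en-1-yl]-6-(triisopropylsilyloxy)chroman (epimers at C4 and at the sulfone carbon), via lithiated sulfone 22 (not isolated)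
Conditions: 21 (1.3 equiv), n-BuLi (1.25 equiv), THF–HMPA 5:1, −78 °C; then 14, −78 to −20 °C
Reagents that add atoms: none
Why: The soft α-sulfonyl carbanion displaces the triflate by SN2 at its α-carbon with the E alkene preserved, elimination is impossible, and C2 is not involved.

Step 17
Reactants: 23 (2R)-4-(tert-butyldimethylsilyloxy)-2-methyl-2-[(3E)-4-methyl-2-(phenylsulfonyl)-6-(2,6,6-trimethylcyclohex-1-en-1-yl)hex-3-en-1-yl]-6-(triisopropylsilyloxy)chroman
Product: 24 (2S)-4-(tert-butyldimethylsilyloxy)-2-methyl-2-[(3E)-4-methyl-6-(2,6,6-trimethylcyclohex-1-en-1-yl)hex-3-en-1-yl]-6-(triisopropylsilyloxy)chroman (C4 epimers)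
Conditions: PdCl2(dppp) (10 mol %), LiEt3BH (3 equiv), THF, 0 °C
Reagents that add atoms: none
Why: In this Pd-catalysed reductive desulfonylation zerovalent palladium ionises the allyl sulfone to a π-allyl complex and hydride goes to the less substituted terminus, which keeps the trisubstituted E alkene in place (the descriptor at C2 changes from R to S only through CIP ranking).

Step 18
Reactants: 24 (2S)-4-(tert-butyldimethylsilyloxy)-2-methyl-2-[(3E)-4-methyl-6-(2,6,6-trimethylcyclohex-1-en-1-yl)hex-3-en-1-yl]-6-(triisopropylsilyloxy)chroman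
Product: 25 (2S)-2-methyl-2-[(3E)-4-methyl-6-(2,6,6-trimethylcyclohex-1-en-1-yl)hex-3-en-1-yl]chroman-4,6-diol (C4 epimers)
Conditions: n-Bu4NF (3 equiv), THF, 0 °C to rt, argon; aq. NH4Cl
Reagents that add atoms: none
Why: Fluoride-driven desilylation removes both silyl ethers under conditions that leave the alkenes and the stereocentre alone.

Step 19
Reactants: 25 (2S)-2-methyl-2-[(3E)-4-methyl-6-(2,6,6-trimethylcyclohex-1-en-1-yl)hex-3-en-1-yl]chroman-4,6-diol
Product: 26 (2S)-2-methyl-2-[(3E)-4-methyl-6-(2,6,6-trimethylcyclohex-1-en-1-yl)hex-3-en-1-yl]-2H-chromen-6-ol (CNP0157994.1)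
Conditions: pyridinium p-toluenesulfonate (10 mol %), toluene, 4 Å sieves, 70 °C, argon, dark
Reagents that add atoms: none
Why: In this acid-catalysed E1 dehydration only the benzylic alcohol, whose cation is stabilised by the ortho ring oxygen, ionises under such weak acid and can lose a proton only from C3 (C2 is quaternary), while the isolated alkenes and the C2–O bond are not attacked and exclusion of light prevents electrocyclic ring opening and hence racemisation.

**Compound list**
1 | 3'-methoxyacetophenone | CC(=O)c1cccc(OC)c1 | starting material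
2 | 1-(2-bromo-5-methoxyphenyl)ethanone | CC(=O)c1cc(OC)ccc1Br | intermediate
3 | 1-(2-bromo-5-hydroxyphenyl)ethanone | CC(=O)c1cc(O)ccc1Br | intermediate
4 | 1-[2-bromo-5-(triisopropylsilyloxy)phenyl]ethanone | CC(=O)c1cc(O[Si](C(C)C)(C(C)C)C(C)C)ccc1Br | intermediate
5 | {1-[2-bromo-5-(triisopropylsilyloxy)phenyl]ethenyloxy}trimethylsilane | C=C(O[Si](C)(C)C)c1cc(O[Si](C(C)C)(C(C)C)C(C)C)ccc1Br | intermediate
6 | methyl pyruvate | CC(=O)C(=O)OC | starting material
7 | methyl (R)-4-[2-bromo-5-(triisopropylsilyloxy)phenyl]-2-methyl-4-oxo-2-(trimethylsilyloxy)butanoate (not isolated) | COC(=O)[C@](C)(O[Si](C)(C)C)CC(=O)c1cc(O[Si](C(C)C)(C(C)C)C(C)C)ccc1Br | intermediate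
8 | methyl (R)-4-[2-bromo-5-(triisopropylsilyloxy)phenyl]-2-hydroxy-2-methyl-4-oxobutanoate | COC(=O)[C@](C)(O)CC(=O)c1cc(O[Si](C(C)C)(C(C)C)C(C)C)ccc1Br | intermediate
9 | (2R)-4-[2-bromo-5-(triisopropylsilyloxy)phenyl]-2-methylbutane-1,2,4-triol, C4 epimers | OC[C@](C)(O)CC(O)c1cc(O[Si](C(C)C)(C(C)C)C(C)C)ccc1Br | intermediate
10 | (2R)-4-[2-bromo-5-(triisopropylsilyloxy)phenyl]-2,4-dihydroxy-2-methylbutyl pivalate | CC(C)(C)C(=O)OC[C@](C)(O)CC(O)c1cc(O[Si](C(C)C)(C(C)C)C(C)C)ccc1Br | intermediate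
11 | (2R)-4-[2-bromo-5-(triisopropylsilyloxy)phenyl]-4-(tert-butyldimethylsilyloxy)-2-hydroxy-2-methylbutyl pivalate | CC(C)(C)C(=O)OC[C@](C)(O)CC(O[Si](C)(C)C(C)(C)C)c1cc(O[Si](C(C)C)(C(C)C)C(C)C)ccc1Br | intermediate
12 | [(2R)-4-(tert-butyldimethylsilyloxy)-2-methyl-6-(triisopropylsilyloxy)chroman-2-yl]methyl pivalate | CC(C)(C)C(=O)OC[C@@]1(C)CC(O[Si](C)(C)C(C)(C)C)c2cc(O[Si](C(C)C)(C(C)C)C(C)C)ccc2O1 | intermediate
13 | [(2R)-4-(tert-butyldimethylsilyloxy)-2-methyl-6-(triisopropylsilyloxy)chroman-2-yl]methanol | OC[C@@]1(C)CC(O[Si](C)(C)C(C)(C)C)c2cc(O[Si](C(C)C)(C(C)C)C(C)C)ccc2O1 | intermediate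
14 | [(2R)-4-(tert-butyldimethylsilyloxy)-2-methyl-6-(triisopropylsilyloxy)chroman-2-yl]methyl trifluoromethanesulfonate | FC(F)(F)S(=O)(=O)OC[C@@]1(C)CC(O[Si](C)(C)C(C)(C)C)c2cc(O[Si](C(C)C)(C(C)C)C(C)C)ccc2O1 | intermediate
15 | dihydro-β-ionone | CC(=O)CCC1=C(C)CCCC1(C)C | starting material
16 | triethyl phosphonoacetate | CCOC(=O)CP(=O)(OCC)OCC | starting material
17 | sodium salt of triethyl phosphonoacetate (not isolated) | [Na+].CCOC(=O)[CH-]P(=O)(OCC)OCC | intermediate
18 | ethyl (2E)-3-methyl-5-(2,6,6-trimethylcyclohex-1-en-1-yl)pent-2-enoate | CCOC(=O)/C=C(\C)CCC1=C(C)CCCC1(C)C | intermediate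
19 | (2E)-3-methyl-5-(2,6,6-trimethylcyclohex-1-en-1-yl)pent-2-en-1-ol | OC/C=C(\C)CCC1=C(C)CCCC1(C)C | intermediate
20 | 2-[(3E)-5-bromo-3-methylpent-3-en-1-yl]-1,3,3-trimethylcyclohexene | BrC/C=C(\C)CCC1=C(C)CCCC1(C)C | intermediate
21 | (2E)-3-methyl-5-(2,6,6-trimethylcyclohex-1-en-1-yl)pent-2-en-1-yl phenyl sulfone | O=S(=O)(C/C=C(\C)CCC1=C(C)CCCC1(C)C)c1ccccc1 | intermediate
22 | α-lithio derivative of sulfone 21 (not isolated) | [Li]C(/C=C(\C)CCC1=C(C)CCCC1(C)C)S(=O)(=O)c1ccccc1 | intermediate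
23 | (2R)-4-(tert-butyldimethylsilyloxy)-2-methyl-2-[(3E)-4-methyl-2-(phenylsulfonyl)-6-(2,6,6-trimethylcyclohex-1-en-1-yl)hex-3-en-1-yl]-6-(triisopropylsilyloxy)chroman | O=S(=O)(c1ccccc1)C(C[C@@]1(C)CC(O[Si](C)(C)C(C)(C)C)c2cc(O[Si](C(C)C)(C(C)C)C(C)C)ccc2O1)/C=C(\C)CCC1=C(C)CCCC1(C)C | intermediate
24 | (2S)-4-(tert-butyldimethylsilyloxy)-2-methyl-2-[(3E)-4-methyl-6-(2,6,6-trimethylcyclohex-1-en-1-yl)hex-3-en-1-yl]-6-(triisopropylsilyloxy)chroman | CC1=C(CC/C(C)=C/CC[C@@]2(C)CC(O[Si](C)(C)C(C)(C)C)c3cc(O[Si](C(C)C)(C(C)C)C(C)C)ccc3O2)C(C)(C)CCC1 | intermediate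
25 | (2S)-2-methyl-2-[(3E)-4-methyl-6-(2,6,6-trimethylcyclohex-1-en-1-yl)hex-3-en-1-yl]chroman-4,6-diol | CC1=C(CC/C(C)=C/CC[C@@]2(C)CC(O)c3cc(O)ccc3O2)C(C)(C)CCC1 | intermediate
26 | (2S)-2-methyl-2-[(3E)-4-methyl-6-(2,6,6-trimethylcyclohex-1-en-1-yl)hex-3-en-1-yl]-2H-chromen-6-ol | CC1=C(CC/C(C)=C/CC[C@@]2(C)C=Cc3cc(O)ccc3O2)C(C)(C)CCC1 | target

**Step count**
Total steps: 19. Longest linear sequence: 15 (steps 1–11, then 16–19).

**The three steps most likely to fail**

**Step 5: rate or ee with the untested ortho-bromoaryl enol silane.**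
The fallback takes the aryl group out of the aldol and brings it in later as a Grignard reagent.
- It sets out from 6. The same Cu(OTf)2/(R,R)-t-Bu-box catalyst is used with 1-(ethylsulfanyl)-1-(trimethylsilyloxy)ethene, the nucleophile class for which this aldol works best. Acidic work-up gives methyl (R)-4-(ethylsulfanyl)-2-hydroxy-2-methyl-4-oxobutanoate F1.
- Fukuyama reduction (Et3SiH, Pd on carbon, acetone, rt) gives methyl (R)-2-hydroxy-2-methyl-4-oxobutanoate F2.
- Commercial 4-bromo-3-iodophenol is silylated (TIPSCl, imidazole) to (4-bromo-3-iodophenoxy)triisopropylsilane F3.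
- Iodine–magnesium exchange (i-PrMgCl·LiCl, THF, −40 °C) gives [2-bromo-5-(triisopropylsilyloxy)phenyl]magnesium chloride F4.
- 2.2 equiv of F4 add to the aldehyde of F2 at −78 °C. The resulting alkoxide closes onto the ester to give (3R)-5-[2-bromo-5-(triisopropylsilyloxy)phenyl]-3-hydroxy-3-methyldihydrofuran-2(3H)-one F5.
- LiBH4 opens F5 to triol 9, where the route is rejoined.

**Step 9: hydrodebromination instead of C–O coupling on the electron-rich, ortho-branched bromide.**
The fallback closes the pyran ring from the other side. The phenol oxygen is placed on the arene first and attacks C2 of an epoxide with inversion, so the mirror-image aldol adduct is required.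
- It sets out from 5 and 6. Cu(OTf)2/(S,S)-t-Bu-box gives methyl (S)-4-[2-bromo-5-(triisopropylsilyloxy)phenyl]-2-hydroxy-2-methyl-4-oxobutanoate F6.
- LiBH4 gives (2S)-4-[2-bromo-5-(triisopropylsilyloxy)phenyl]-2-methylbutane-1,2,4-triol F7.
- TsCl/pyridine at 0 °C gives (2S)-4-[2-bromo-5-(triisopropylsilyloxy)phenyl]-2,4-dihydroxy-2-methylbutyl 4-methylbenzenesulfonate F8.
- TBSCl/imidazole gives (2S)-4-[2-bromo-5-(triisopropylsilyloxy)phenyl]-4-(tert-butyldimethylsilyloxy)-2-hydroxy-2-methylbutyl 4-methylbenzenesulfonate F9.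
- NaH in THF closes (2S)-2-{2-[2-bromo-5-(triisopropylsilyloxy)phenyl]-2-(tert-butyldimethylsilyloxy)ethyl}-2-methyloxirane F10.
- n-BuLi is added at −78 °C in the presence of B(Oi-Pr)3, followed by NaBO3·4H2O. This turns C–Br into C–OH and gives 2-{1-(tert-butyldimethylsilyloxy)-2-[(2S)-2-methyloxiran-2-yl]ethyl}-4-(triisopropylsilyloxy)phenol F11.
- Catalytic camphorsulfonic acid (CH2Cl2, −20 °C) triggers 6-exo opening at the tertiary epoxide carbon with inversion. This gives alcohol 13 directly, where the route is rejoined.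

**Step 16: SN2 at a neopentyl-type carbon.**
The fallback replaces the displacement by a B-alkyl Suzuki–Miyaura coupling, which forms C2'–C3' instead of C1'–C2'.
- It sets out from 13. Dess–Martin oxidation gives (2R)-4-(tert-butyldimethylsilyloxy)-2-methyl-6-(triisopropylsilyloxy)chroman-2-carbaldehyde F12.
- Wittig methylenation (Ph3P=CH2, THF) gives (2R)-4-(tert-butyldimethylsilyloxy)-2-ethenyl-2-methyl-6-(triisopropylsilyloxy)chroman F13.
- 9-BBN-H in THF gives 9-{2-[(2S)-4-(tert-butyldimethylsilyloxy)-2-methyl-6-(triisopropylsilyloxy)chroman-2-yl]ethyl}-9-borabicyclo[3.3.1]nonane F14.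
- The coupling partner is made from 15. LDA then ClP(O)(OEt)2 gives diethyl 4-(2,6,6-trimethylcyclohex-1-en-1-yl)but-1-en-2-yl phosphate F15.
- More LDA eliminates F15 to 2-(but-3-yn-1-yl)-1,3,3-trimethylcyclohexene F16.
- Negishi carboalumination (AlMe3, Cp2ZrCl2, CH2Cl2) followed by I2 gives 2-[(3E)-4-iodo-3-methylbut-3-en-1-yl]-1,3,3-trimethylcyclohexene F17 as essentially one isomer.
- Coupling of F14 with F17 (PdCl2(dppf), AsPh3, Cs2CO3, DMF–THF–H2O, rt) proceeds with retention of alkene geometry. It gives 24, where the route is rejoined; steps 11, 12–15 and 17 are then not needed.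

**Further compounds**
F1 | step 5 | methyl (R)-4-(ethylsulfanyl)-2-hydroxy-2-methyl-4-oxobutanoate | COC(=O)[C@](C)(O)CC(=O)SCC
F2 | step 5 | methyl (R)-2-hydroxy-2-methyl-4-oxobutanoate | COC(=O)[C@](C)(O)CC=O
F3 | step 5 | (4-bromo-3-iodophenoxy)triisopropylsilane | CC(C)[Si](Oc1ccc(Br)c(I)c1)(C(C)C)C(C)C
F4 | step 5 | [2-bromo-5-(triisopropylsilyloxy)phenyl]magnesium chloride | CC(C)[Si](Oc1ccc(Br)c([Mg]Cl)c1)(C(C)C)C(C)C
F5 | step 5 | (3R)-5-[2-bromo-5-(triisopropylsilyloxy)phenyl]-3-hydroxy-3-methyldihydrofuran-2(3H)-one | C[C@@]1(O)CC(c2cc(O[Si](C(C)C)(C(C)C)C(C)C)ccc2Br)OC1=O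
F6 | step 9 | methyl (S)-4-[2-bromo-5-(triisopropylsilyloxy)phenyl]-2-hydroxy-2-methyl-4-oxobutanoate | COC(=O)[C@@](C)(O)CC(=O)c1cc(O[Si](C(C)C)(C(C)C)C(C)C)ccc1Br
F7 | step 9 | (2S)-4-[2-bromo-5-(triisopropylsilyloxy)phenyl]-2-methylbutane-1,2,4-triol | OC[C@@](C)(O)CC(O)c1cc(O[Si](C(C)C)(C(C)C)C(C)C)ccc1Br
F8 | step 9 | (2S)-4-[2-bromo-5-(triisopropylsilyloxy)phenyl]-2,4-dihydroxy-2-methylbutyl 4-methylbenzenesulfonate | Cc1ccc(cc1)S(=O)(=O)OC[C@@](C)(O)CC(O)c1cc(O[Si](C(C)C)(C(C)C)C(C)C)ccc1Br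
F9 | step 9 | (2S)-4-[2-bromo-5-(triisopropylsilyloxy)phenyl]-4-(tert-butyldimethylsilyloxy)-2-hydroxy-2-methylbutyl 4-methylbenzenesulfonate | Cc1ccc(cc1)S(=O)(=O)OC[C@@](C)(O)CC(O[Si](C)(C)C(C)(C)C)c1cc(O[Si](C(C)C)(C(C)C)C(C)C)ccc1Br
F10 | step 9 | (2S)-2-{2-[2-bromo-5-(triisopropylsilyloxy)phenyl]-2-(tert-butyldimethylsilyloxy)ethyl}-2-methyloxirane | C[C@]1(CC(O[Si](C)(C)C(C)(C)C)c2cc(O[Si](C(C)C)(C(C)C)C(C)C)ccc2Br)CO1
F11 | step 9 | 2-{1-(tert-butyldimethylsilyloxy)-2-[(2S)-2-methyloxiran-2-yl]ethyl}-4-(triisopropylsilyloxy)phenol | C[C@]1(CC(O[Si](C)(C)C(C)(C)C)c2cc(O[Si](C(C)C)(C(C)C)C(C)C)ccc2O)CO1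
F12 | step 16 | (2R)-4-(tert-butyldimethylsilyloxy)-2-methyl-6-(triisopropylsilyloxy)chroman-2-carbaldehyde | O=C[C@@]1(C)CC(O[Si](C)(C)C(C)(C)C)c2cc(O[Si](C(C)C)(C(C)C)C(C)C)ccc2O1
F13 | step 16 | (2R)-4-(tert-butyldimethylsilyloxy)-2-ethenyl-2-methyl-6-(triisopropylsilyloxy)chroman | C=C[C@@]1(C)CC(O[Si](C)(C)C(C)(C)C)c2cc(O[Si](C(C)C)(C(C)C)C(C)C)ccc2O1
F14 | step 16 | 9-{2-[(2S)-4-(tert-butyldimethylsilyloxy)-2-methyl-6-(triisopropylsilyloxy)chroman-2-yl]ethyl}-9-borabicyclo[3.3.1]nonane | C(C[C@@]1(C)CC(O[Si](C)(C)C(C)(C)C)c2cc(O[Si](C(C)C)(C(C)C)C(C)C)ccc2O1)B1C2CCCC1CCC2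
F15 | step 16 | diethyl 4-(2,6,6-trimethylcyclohex-1-en-1-yl)but-1-en-2-yl phosphate | C=C(CCC1=C(C)CCCC1(C)C)OP(=O)(OCC)OCC
F16 | step 16 | 2-(but-3-yn-1-yl)-1,3,3-trimethylcyclohexene | C#CCCC1=C(C)CCCC1(C)C
F17 | step 16 | 2-[(3E)-4-iodo-3-methylbut-3-en-1-yl]-1,3,3-trimethylcyclohexene | I/C=C(\C)CCC1=C(C)CCCC1(C)C
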